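**Plan**
- Retrosynthesis (target azulene numbering): the veratrate C–O and the C5=C6 unsaturation are removed last, and the C4 carbinol is traced to a C4 ketone. The hydroazulene is then cut at two bonds at once, C5–C6 and the ring-fusion bond C3a–C8a.
- Enabling feature: the seven-membered ring carries oxygen at C4 and C7 (1,4-related). C3a–C4(O)–C5 is therefore an oxyallyl unit and C6–C7(O)–C8–C8a a 2-oxy-1,3-diene, with the cyclopentane carbons C1–C3 as a three-atom tether. This is the retron of an intramolecular oxyallyl cation–diene (4+3) cycloaddition.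
- Forward: ozonolysis of (S)-terpinen-4-ol gives both arms of the carbinol with the right lengths. The ketone arm is extended to an (E)-enone and then a 2-silyloxydiene, the other arm to a chloromethyl ketone. One operation then folds the chain into the cyclopentane and the cycloheptene together.
- Stereochemistry: C3 comes from the chiral pool; C3a and C8a are set in the cycloaddition (π-face by C3, trans fusion by cation/diene geometry); C4 by hydroxyl-directed hydride delivery.

Key step: step 8

Remark: target azulene numbering is used for all bicyclic compounds; the C6 configuration in 19–23 is drawn as the concerted cycloaddition predicts and is of no consequence, since C6 becomes sp2 in step 12. (S)-(+)-Terpinen-4-ol is assumed to be bought enantiopure.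

**Step 1**
Reactants: 1 (S)-(+)-terpinen-4-ol; 2 triethylsilyl trifluoromethanesulfonate
Product: 3 triethyl{[(1S)-4-methyl-1-(propan-2-yl)cyclohex-3-en-1-yl]oxy}silane
Conditions: TESOTf, 2,6-lutidine, CH2Cl2, 0 °C to rt
Reagents that add atoms: triethylsilyl trifluoromethanesulfonate, CC[Si](CC)(CC)OS(=O)(=O)C(F)(F)F
Why: Silylation of a hindered tertiary alcohol with a silyl triflate and 2,6-lutidine is standard and masks the hydroxyl for the carbonyl chemistry that follows, without touching the stereocenter.

**Step 2**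
Reactants: 3 silyl ether; 4 ozone; 5 sodium chlorite
Product: 7 (3S)-6-oxo-3-(propan-2-yl)-3-[(triethylsilyl)oxy]heptanoic acid, via keto aldehyde 6 (not isolated)
Conditions: O3, CH2Cl2/MeOH, −78 °C; Me2S, −78 °C to rt; then NaClO2, NaH2PO4, 2-methyl-2-butene, t-BuOH/H2O, 0 °C to rt
Reagents that add atoms: ozone, O=[O+][O-]; sodium chlorite, [Na+].[O-]Cl=O
Why: Ozonolysis of the trisubstituted ring alkene with reductive work-up opens the cyclohexene to a methyl ketone and an aldehyde, and Pinnick oxidation converts only the aldehyde to the acid, the carbinol stereocenter being carried over unchanged.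

**Step 3**
Reactants: 7 keto acid; 8 diethyl [2-(methoxy(methyl)amino)-2-oxoethyl]phosphonate
Product: 9 (3S,6E)-8-[methoxy(methyl)amino]-6-methyl-8-oxo-3-(propan-2-yl)-3-[(triethylsilyl)oxy]oct-6-enoic acid
Conditions: NaH (3 equiv), THF, 0 to 45 °C; aq. citric acid
Reagents that add atoms: diethyl [2-(methoxy(methyl)amino)-2-oxoethyl]phosphonate, CCOP(=O)(OCC)CC(=O)N(C)OC
Why: Horner–Wadsworth–Emmons olefination of the methyl ketone (the carboxylate is inert) should favour the (E)-alkene with the longer chain trans to the amide carbonyl, the minor geometric isomer being removed by chromatography.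

**Step 4**
Reactants: 9 Weinreb amide acid; 10 ethylmagnesium bromide
Product: 11 (3S,6E)-6-methyl-8-oxo-3-(propan-2-yl)-3-[(triethylsilyl)oxy]dec-6-enoic acid
Conditions: EtMgBr (3.5 equiv), THF, −20 to 0 °C; aq. NH4Cl
Reagents that add atoms: ethylmagnesium bromide, CC[Mg]Br
Why: In this Weinreb ketone synthesis the Grignard reagent adds once, in 1,2-fashion, to the N-methoxy-N-methylamide through the stable magnesium chelate, while the magnesium carboxylate formed first does not react.

**Step 5**
Reactants: 11 enone acid; 12 (trimethylsilyl)diazomethane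
Product: 13 methyl (3S,6E)-6-methyl-8-oxo-3-(propan-2-yl)-3-[(triethylsilyl)oxy]dec-6-enoate
Conditions: TMSCHN2, PhMe/MeOH, 0 °C
Reagents that add atoms: (trimethylsilyl)diazomethane, C[Si](C)(C)C=[N+]=[N-]
Why: Methyl esterification with TMS-diazomethane in methanol is neutral, so the enone and the β-silyloxy ester unit (prone to E1cB under base) are left intact.

**Step 6**
Reactants: 13 enone ester; 14 triisopropylsilyl trifluoromethanesulfonate
Product: 15 methyl (3S,6E,8Z)-6-methyl-3-(propan-2-yl)-3-[(triethylsilyl)oxy]-8-{[tri(propan-2-yl)silyl]oxy}deca-6,8-dienoate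
Conditions: TIPSOTf, Et3N, CH2Cl2, −78 to 0 °C
Reagents that add atoms: triisopropylsilyl trifluoromethanesulfonate, CC(C)[Si](C(C)C)(C(C)C)OS(=O)(=O)C(F)(F)F
Why: Soft enolisation (silyl triflate/amine) at the α′-methylene of the enone gives the cross-conjugated 2-silyloxydiene, should favour the (Z)-enol ether (methyl cis to oxygen), and does not enolise the ester.

**Step 7**
Reactants: 15 dienol ether ester; 16 chloroiodomethane
Product: 17 (4S,7E,9Z)-1-chloro-7-methyl-4-(propan-2-yl)-4-[(triethylsilyl)oxy]-9-{[tri(propan-2-yl)silyl]oxy}undeca-7,9-dien-2-one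
Conditions: ICH2Cl, MeLi·LiBr, THF/Et2O, −78 °C; aq. NH4Cl
Reagents that add atoms: chloroiodomethane, ClCI
Why: Chloromethyllithium made in situ by iodine–lithium exchange adds to the methyl ester to give a tetrahedral intermediate that is stable at −78 °C and collapses on quench to the chloromethyl ketone (halomethyllithium ester homologation), the bulky silyl enol ether being inert at this temperature.

**Step 8**
Reactants: 17 chloromethyl ketone
Product: 19 (3R,3aR,6R,8aR)-6,8a-dimethyl-3-(propan-2-yl)-3-[(triethylsilyl)oxy]-7-{[tri(propan-2-yl)silyl]oxy}-2,3,3a,5,6,8a-hexahydroazulen-4(1H)-one, via oxyallyl cation 18 (not isolated)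
Conditions: Et3N, LiClO4 (3 M in Et2O), 0.01 M, rt
Reagents that add atoms: none
Why: Triethylamine in the strongly ionising LiClO4/ether medium enolises the chloromethyl ketone toward C3a and chloride leaves from C5, giving the W-shaped 2-oxidoallyl cation 18 (carbinol carbon cis to the oxyallyl oxygen), which adds across the two termini of the tethered 2-silyloxydiene in an asynchronous [4π(4C)+2π(3C)] cycloaddition; the closest known reaction type is the intramolecular (4+3) cycloaddition of α-haloketone-derived oxyallyl cations with tethered 1,3-dienes to give hydroazulenones. The cyclopentane is closed by the C3a–C8a bond between the substituted cation terminus and the tether-bearing diene terminus (5-exo-type closure through the three-atom tether), and the cycloheptene by the suprafacial–suprafacial union of the oxyallyl carbons C3a, C4, C5 with the diene carbons C6, C7, C8, C8a. The trans ring fusion (3a-H α, 8a-CH3 β) should follow from the extended (exo) transition state of the W-cation with the (E)-diene terminus (tether outside, methyl inside), preferred because the compact alternative stacks the oxyallyl C–O over the bulky C7 silyloxy group. The π-face is set by the C3 stereocenter: with the tether perpendicular to the cation plane, the isopropyl group avoids the allylic position eclipsing the oxyallyl C–O and the silyloxy group takes it (inside-alkoxy arrangement), so O-3 ends cis to C4 and the isopropyl group cis to 3a-H, while the C6 methyl follows from the (Z)-enol ether and is erased later. The step needs (4+3) periselectivity over Favorskii rearrangement, E1cB loss of silanolate from the C3a enolate and (3+2) capture, which the non-nucleophilic ionising medium, the electron-rich diene and the tether (only the 5,7-fused mode is within reach) should secure. It delivers C4 as a free ketone and C7 as a regiodefined silyl enol ether, so the two ring oxygens arrive already differentiated.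

**Step 9**
Reactants: 19 cycloadduct
Product: 20 (3R,3aR,6R,8aR)-3-hydroxy-6,8a-dimethyl-3-(propan-2-yl)perhydroazulene-4,7-dione
Conditions: HF·pyridine, pyridine/THF, 0 °C to rt
Reagents that add atoms: none
Why: Buffered fluoride cleaves both Si–O bonds (the enol ether is protonated at C8 to give the C7 ketone, the tertiary silyl ether gives the free 3-OH) under conditions mild enough that retro-aldol cleavage or dehydration of the β-hydroxy ketone should be avoided.

**Step 10**
Reactants: 20 hydroxy diketone
Product: 21 (3R,3aS,4S,6R,8aR)-3,4-dihydroxy-6,8a-dimethyl-3-(propan-2-yl)perhydroazulen-7-one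
Conditions: Me4NBH(OAc)3, MeCN/AcOH, −25 °C
Reagents that add atoms: none
Why: In this Evans–Saksena hydroxyl-directed reduction the 3-OH exchanges onto boron and delivers hydride intramolecularly to the β-face of the C4 carbonyl, which should give the 4α (4S) carbinol, while the remote C7 ketone is not reduced by triacetoxyborohydride.

**Step 11**
Reactants: 21 diol; 22 3,4-dimethoxybenzoyl chloride
Product: 23 (3R,3aS,4S,6R,8aR)-3-hydroxy-6,8a-dimethyl-7-oxo-3-(propan-2-yl)perhydroazulen-4-yl 3,4-dimethoxybenzoate
Conditions: Et3N, DMAP (cat.), CH2Cl2, 0 °C to rt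
Reagents that add atoms: 3,4-dimethoxybenzoyl chloride, COc1ccc(C(Cl)=O)cc1OC
Why: DMAP-catalysed acyl transfer esterifies the secondary 4-OH, the tertiary 3-OH being too hindered to react, and the C4 configuration is retained.

**Step 12**
Reactants: 23 keto ester; 24 trimethylsilyl trifluoromethanesulfonate
Product: 27 (3R,3aS,4S,8aR)-3-hydroxy-6,8a-dimethyl-7-oxo-3-(propan-2-yl)-1,2,3,3a,4,7,8,8a-octahydroazulen-4-yl 3,4-dimethoxybenzoate, via bis-silyl intermediate 25 (not isolated), via silyl-protected enone 26 (not isolated)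
Conditions: TMSOTf, Et3N, CH2Cl2, 0 °C to rt; Pd(OAc)2, MeCN, rt; 1 M HCl, THF, 0 °C
Reagents that add atoms: none
Why: In this Saegusa–Ito oxidation the thermodynamic silyl enol ether forms toward the methyl-bearing C6 (the C8 side cannot desaturate because C8a is quaternary), Pd(II)-mediated β-hydride elimination from C5 should give the conjugated endocyclic enone, and the tertiary trimethylsilyl ether formed alongside is cleaved in the acidic work-up without affecting any stereocenter of the target.

**Compound list**
1 | (S)-(+)-terpinen-4-ol, (1S)-4-methyl-1-(propan-2-yl)cyclohex-3-en-1-ol | CC1=CC[C@](O)(C(C)C)CC1 | starting material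
2 | triethylsilyl trifluoromethanesulfonate | CC[Si](CC)(CC)OS(=O)(=O)C(F)(F)F | starting material
3 | triethyl{[(1S)-4-methyl-1-(propan-2-yl)cyclohex-3-en-1-yl]oxy}silane | CC1=CC[C@](O[Si](CC)(CC)CC)(C(C)C)CC1 | intermediate
4 | ozone | O=[O+][O-] | starting material
5 | sodium chlorite | [Na+].[O-]Cl=O | starting material
6 | (3S)-6-oxo-3-(propan-2-yl)-3-[(triethylsilyl)oxy]heptanal (not isolated) | O=CC[C@](O[Si](CC)(CC)CC)(C(C)C)CCC(C)=O | intermediate
7 | (3S)-6-oxo-3-(propan-2-yl)-3-[(triethylsilyl)oxy]heptanoic acid | OC(=O)C[C@](O[Si](CC)(CC)CC)(C(C)C)CCC(C)=O | intermediate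
8 | diethyl [2-(methoxy(methyl)amino)-2-oxoethyl]phosphonate | CCOP(=O)(OCC)CC(=O)N(C)OC | starting material
9 | (3S,6E)-8-[methoxy(methyl)amino]-6-methyl-8-oxo-3-(propan-2-yl)-3-[(triethylsilyl)oxy]oct-6-enoic acid | OC(=O)C[C@](O[Si](CC)(CC)CC)(C(C)C)CC/C(C)=C/C(=O)N(C)OC | intermediate
10 | ethylmagnesium bromide | CC[Mg]Br | starting material
11 | (3S,6E)-6-methyl-8-oxo-3-(propan-2-yl)-3-[(triethylsilyl)oxy]dec-6-enoic acid | OC(=O)C[C@](O[Si](CC)(CC)CC)(C(C)C)CC/C(C)=C/C(=O)CC | intermediate
12 | (trimethylsilyl)diazomethane | C[Si](C)(C)C=[N+]=[N-] | starting material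
13 | methyl (3S,6E)-6-methyl-8-oxo-3-(propan-2-yl)-3-[(triethylsilyl)oxy]dec-6-enoate | COC(=O)C[C@](O[Si](CC)(CC)CC)(C(C)C)CC/C(C)=C/C(=O)CC | intermediate
14 | triisopropylsilyl trifluoromethanesulfonate | CC(C)[Si](C(C)C)(C(C)C)OS(=O)(=O)C(F)(F)F | starting material
15 | methyl (3S,6E,8Z)-6-methyl-3-(propan-2-yl)-3-[(triethylsilyl)oxy]-8-{[tri(propan-2-yl)silyl]oxy}deca-6,8-dienoate | COC(=O)C[C@](O[Si](CC)(CC)CC)(C(C)C)CC/C(C)=C/C(O[Si](C(C)C)(C(C)C)C(C)C)=C/C | intermediate
16 | chloroiodomethane | ClCI | starting material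
17 | (4S,7E,9Z)-1-chloro-7-methyl-4-(propan-2-yl)-4-[(triethylsilyl)oxy]-9-{[tri(propan-2-yl)silyl]oxy}undeca-7,9-dien-2-one | ClCC(=O)C[C@](O[Si](CC)(CC)CC)(C(C)C)CC/C(C)=C/C(O[Si](C(C)C)(C(C)C)C(C)C)=C/C | intermediate
18 | 2-oxidoallyl cation (zwitterion) from 17 by loss of HCl, W-shaped (not isolated) | [O-]C(=C)[CH+][C@](O[Si](CC)(CC)CC)(C(C)C)CC/C(C)=C/C(O[Si](C(C)C)(C(C)C)C(C)C)=C/C | intermediate
19 | (3R,3aR,6R,8aR)-6,8a-dimethyl-3-(propan-2-yl)-3-[(triethylsilyl)oxy]-7-{[tri(propan-2-yl)silyl]oxy}-2,3,3a,5,6,8a-hexahydroazulen-4(1H)-one (trans-fused, C7=C8 silyl enol ether) | O=C2C[C@@H](C)C(O[Si](C(C)C)(C(C)C)C(C)C)=C[C@@]3(C)CC[C@@](O[Si](CC)(CC)CC)(C(C)C)[C@H]23 | intermediate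
20 | (3R,3aR,6R,8aR)-3-hydroxy-6,8a-dimethyl-3-(propan-2-yl)perhydroazulene-4,7-dione | O=C2C[C@@H](C)C(=O)C[C@@]3(C)CC[C@@](O)(C(C)C)[C@H]23 | intermediate
21 | (3R,3aS,4S,6R,8aR)-3,4-dihydroxy-6,8a-dimethyl-3-(propan-2-yl)perhydroazulen-7-one | O[C@H]2C[C@@H](C)C(=O)C[C@@]3(C)CC[C@@](O)(C(C)C)[C@H]23 | intermediate
22 | 3,4-dimethoxybenzoyl chloride | COc1ccc(C(Cl)=O)cc1OC | starting material
23 | (3R,3aS,4S,6R,8aR)-3-hydroxy-6,8a-dimethyl-7-oxo-3-(propan-2-yl)perhydroazulen-4-yl 3,4-dimethoxybenzoate | COc1ccc(C(=O)O[C@H]2C[C@@H](C)C(=O)C[C@@]3(C)CC[C@@](O)(C(C)C)[C@H]23)cc1OC | intermediate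
24 | trimethylsilyl trifluoromethanesulfonate | C[Si](C)(C)OS(=O)(=O)C(F)(F)F | starting material
25 | 3-O-trimethylsilyl ether and C6=C7 trimethylsilyl enol ether of 23 (not isolated) | COc1ccc(C(=O)O[C@H]2CC(C)=C(O[Si](C)(C)C)C[C@@]3(C)CC[C@@](O[Si](C)(C)C)(C(C)C)[C@H]23)cc1OC | intermediate
26 | 3-O-trimethylsilyl ether of 27 (not isolated) | COc1ccc(C(=O)O[C@H]2C=C(C)C(=O)C[C@@]3(C)CC[C@@](O[Si](C)(C)C)(C(C)C)[C@H]23)cc1OC | intermediate
27 | (3R,3aS,4S,8aR)-3-hydroxy-6,8a-dimethyl-7-oxo-3-(propan-2-yl)-1,2,3,3a,4,7,8,8a-octahydroazulen-4-yl 3,4-dimethoxybenzoate | COc1ccc(C(=O)O[C@H]2C=C(C)C(=O)C[C@@]3(C)CC[C@@](O)(C(C)C)[C@H]23)cc1OC | target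

**Step count and risks**
Total steps: 12. Longest linear sequence: 12 (fully linear from 1).

Steps most likely to fail:

1. Step 8. What may go wrong: β-elimination of the silyloxy group from the C3a enolate, or Favorskii-type collapse, may outrun chloride ionisation; the cycloaddition may also proceed through the compact transition state (cis fusion) or on the other π-face. Fallback (the two bonds are made one after the other, setting out from 9 and coming back at 20): borane–dimethyl sulfide reduces the carboxylic acid of 9 to the primary alcohol F1. Isopropenylmagnesium bromide converts the Weinreb amide into the cross-conjugated dienone alcohol F2, and Dess–Martin oxidation gives the dienone aldehyde F3. A secondary-amine catalyst (pyrrolidine/AcOH or a diarylprolinol silyl ether) closes the cyclopentane by intramolecular enamine Michael addition to the β,β-disubstituted enone, giving the formyl cyclopentane F4. The acyl radical generated from the aldehyde C–H (tetrabutylammonium decatungstate, 365 nm) then closes the seven-membered ring by 7-endo Giese addition to the isopropenyl ketone, giving the silyl-protected diketone F5. HF·pyridine returns to 20.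

2. Step 10. What may go wrong: the hindered tertiary hydroxyl may fail to bind boron, so that hydride is delivered from the open α-face, or the β-hydroxy ketone may dehydrate in the acidic medium. Fallback (external hydride followed by invertive esterification, setting out from 19 and coming back at 23): NaBH4 in MeOH (or L-Selectride) should reduce the C4 ketone of 19 from the unhindered α-face to the 4β-alcohol F6, with both silyl groups still in place. Mitsunobu esterification with 3,4-dimethoxybenzoic acid (DIAD, PPh3) installs the ester with inversion, giving the bis-silyl 4α-veratrate F7. HF·pyridine removes both silyl groups and returns to 23.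

3. Step 12. What may go wrong: enolisation or β-hydride elimination toward the methyl group (exocyclic methylene), and ionisation of the newly allylic ester by the Pd(0) that is formed. Fallback (the double bond is introduced from the C4 carbonyl before the ester is present, setting out from 19 and coming back at 27): kinetic enolisation of 19 at C5 (LDA, TMSCl, −78 °C) gives the C4=C5 trimethylsilyl enol ether F8. Pd(OAc)2 converts it into the silyloxy dienone F9, and HF·pyridine gives the hydroxy enedione F10. Me4NBH(OAc)3 reduces the C4 carbonyl of this β-hydroxy enone by the same directed delivery to the allylic diol F11. DMAP-catalysed acylation with 22 then gives 27.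

**Further compounds**
F1 | step 8 | (2E,6S)-8-hydroxy-N-methoxy-N,3-dimethyl-6-(propan-2-yl)-6-[(triethylsilyl)oxy]oct-2-enamide | OCC[C@](O[Si](CC)(CC)CC)(C(C)C)CC/C(C)=C/C(=O)N(C)OC
F2 | step 8 | (4E,8S)-10-hydroxy-2,5-dimethyl-8-(propan-2-yl)-8-[(triethylsilyl)oxy]deca-1,4-dien-3-one | OCC[C@](O[Si](CC)(CC)CC)(C(C)C)CC/C(C)=C/C(=O)C(C)=C
F3 | step 8 | (3S,6E)-6,9-dimethyl-8-oxo-3-(propan-2-yl)-3-[(triethylsilyl)oxy]deca-6,9-dienal | O=CC[C@](O[Si](CC)(CC)CC)(C(C)C)CC/C(C)=C/C(=O)C(C)=C
F4 | step 8 | 2-methyl-2-(3-methyl-2-oxobut-3-en-1-yl)-5-(propan-2-yl)-5-[(triethylsilyl)oxy]cyclopentane-1-carbaldehyde, configured as C8a, C3 and C3a of the target | C=C(C)C(=O)C[C@@]1(C)CC[C@@](O[Si](CC)(CC)CC)(C(C)C)[C@@H]1C=O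
F5 | step 8 | 3-O-triethylsilyl ether of 20 | O=C2C[C@@H](C)C(=O)C[C@@]3(C)CC[C@@](O[Si](CC)(CC)CC)(C(C)C)[C@H]23
F6 | step 10 | 4β-alcohol (4R) from 19, both silyl groups retained | O[C@@H]2C[C@@H](C)C(O[Si](C(C)C)(C(C)C)C(C)C)=C[C@@]3(C)CC[C@@](O[Si](CC)(CC)CC)(C(C)C)[C@H]23
F7 | step 10 | 4α-(3,4-dimethoxybenzoate) (4S) with 3-O-triethylsilyl ether and C7=C8 triisopropylsilyl enol ether | COc1ccc(C(=O)O[C@H]2C[C@@H](C)C(O[Si](C(C)C)(C(C)C)C(C)C)=C[C@@]3(C)CC[C@@](O[Si](CC)(CC)CC)(C(C)C)[C@H]23)cc1OC
F8 | step 12 | C4=C5 trimethylsilyl enol ether of 19 | C[Si](C)(C)OC2=C[C@@H](C)C(O[Si](C(C)C)(C(C)C)C(C)C)=C[C@@]3(C)CC[C@@](O[Si](CC)(CC)CC)(C(C)C)[C@H]23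
F9 | step 12 | 5,6-didehydro derivative of 19 (silyloxy dienone) | O=C2C=C(C)C(O[Si](C(C)C)(C(C)C)C(C)C)=C[C@@]3(C)CC[C@@](O[Si](CC)(CC)CC)(C(C)C)[C@H]23
F10 | step 12 | (3R,3aR,8aR)-3-hydroxy-6,8a-dimethyl-3-(propan-2-yl)-2,3,3a,8-tetrahydro-1H-azulene-4,7-dione (hydroxy enedione) | O=C2C=C(C)C(=O)C[C@@]3(C)CC[C@@](O)(C(C)C)[C@H]23
F11 | step 12 | (3R,3aS,4S,8aR)-3,4-dihydroxy-6,8a-dimethyl-3-(propan-2-yl)-1,2,3,3a,4,8-hexahydroazulen-7-one (deacyl target) | O[C@H]2C=C(C)C(=O)C[C@@]3(C)CC[C@@](O)(C(C)C)[C@H]23
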